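The target is cut at the interflavanyl bond C4(upper)–C6(lower) into two 2,3-cis flavan-3,4-diol units, joined late by a silver-triggered Friedel–Crafts reaction. The pyran ring of each unit is closed on one arene, 1,2-bis(benzyloxy)-3-bromo-4-iodobenzene, taken to its Grignard reagent: in one pot this adds to an alpha-benzyloxy-beta-hydroxy aldehyde (C4–C4a bond) and copper catalysis then joins the free hydroxyl to the brominated carbon (O1–C8a bond). The step exploits the three contiguous substituted carbons C8(O)–C8a(O1)–C4a(C4) of ring A of the upper unit. The aldehyde, with C2 and C3 set by an Evans glycolate aldol reaction, carries no ring at all.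

Key step: step 10

Remark: flavan numbering (O1, C2, C3, C4, C4a, C5–C8, C8a) is used for both units and their open-chain precursors. Compound 4 is taken as a catalogue compound (otherwise one step from (S)-4-benzyloxazolidin-2-one and benzyloxyacetyl chloride). Compounds 14, 15, 17 and 18 are carried as mixtures of C4 epimers, so their SMILES leave that centre open. Grignard reagent 13 is made in one batch, kept cold in THF and divided between steps 10 and 12, for which aldehydes 8 and 12 are prepared freshly in parallel.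

Step 1
Reactants: 1 3-bromocatechol
Product: 2 1,2-bis(benzyloxy)-3-bromobenzene
Conditions: BnBr, K2CO3, DMF, 60 °C
Reagents that add atoms: benzyl bromide, BrCc1ccccc1
Why: Williamson ether synthesis masks the two oxygens that end as the 7- and 8-hydroxyls of either unit.

Step 2
Reactants: 2 1,2-bis(benzyloxy)-3-bromobenzene
Product: 3 1,2-bis(benzyloxy)-3-bromo-4-iodobenzene
Conditions: N-iodosuccinimide, CF3CO2H (cat.), MeCN, 0 °C to rt
Reagents that add atoms: N-iodosuccinimide, O=C1CCC(=O)N1I
Why: Electrophilic aromatic iodination should go para to the benzyloxy group on C1, which can conjugate with the ring, whereas the one on C2 is flanked on both sides and twisted out of plane, so iodine enters C4 next to bromine.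

Step 3
Reactants: 4 (S)-4-benzyl-3-[(benzyloxy)acetyl]oxazolidin-2-one; 5 3,4-bis(benzyloxy)benzaldehyde
Product: 6 syn aldol adduct of the upper unit
Conditions: Bu2BOTf, Et3N, CH2Cl2, −78 to 0 °C; then 5, −78 to 0 °C; H2O2, pH 7 buffer, MeOH
Reagents that add atoms: none
Why: Evans syn aldol reaction, in which the Z-boron enolate of the glycolate imide reacts through a chair Zimmerman–Traxler transition state on the face away from the benzyl group of the auxiliary, sets the later C3 and C2 of the upper unit in the syn relation.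

Step 4
Reactants: 6 syn aldol adduct of the upper unit
Product: 7 Weinreb amide of the upper unit
Conditions: MeNH(OMe)·HCl, AlMe3, CH2Cl2, −20 to 0 °C; aq. potassium sodium tartrate
Reagents that add atoms: N,O-dimethylhydroxylamine hydrochloride, CNOC.Cl
Why: Weinreb amide formation by aluminium amide transamination at the exocyclic carbonyl, helped by the free beta-hydroxyl, releases the auxiliary without touching either stereocentre.

Step 5
Reactants: 7 Weinreb amide of the upper unit
Product: 8 (2S,3R)-2-(benzyloxy)-3-[3,4-bis(benzyloxy)phenyl]-3-hydroxypropanal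
Conditions: i-Bu2AlH, THF, −78 °C; aq. potassium sodium tartrate
Reagents that add atoms: none
Why: Weinreb amide reduction should stop at the aldehyde because the chelated tetrahedral aluminium intermediate survives until work-up; the aldehyde is used crude since alpha-alkoxy aldehydes epimerise on storage.

Step 6
Reactants: 4 (S)-4-benzyl-3-[(benzyloxy)acetyl]oxazolidin-2-one; 9 4-(benzyloxy)benzaldehyde
Product: 10 syn aldol adduct of the lower unit
Conditions: Bu2BOTf, Et3N, CH2Cl2, −78 to 0 °C; then 9, −78 to 0 °C; H2O2, pH 7 buffer, MeOH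
Reagents that add atoms: none
Why: Evans syn aldol reaction with the same stereochemical course as in step 3 sets the later C3 and C2 of the lower unit.

Step 7
Reactants: 10 syn aldol adduct of the lower unit
Product: 11 Weinreb amide of the lower unit
Conditions: MeNH(OMe)·HCl, AlMe3, CH2Cl2, −20 to 0 °C; aq. potassium sodium tartrate
Reagents that add atoms: N,O-dimethylhydroxylamine hydrochloride, CNOC.Cl
Why: Weinreb amide formation by aluminium amide transamination removes the auxiliary without epimerisation, as in step 4.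

Step 8
Reactants: 11 Weinreb amide of the lower unit
Product: 12 (2S,3R)-2-(benzyloxy)-3-[4-(benzyloxy)phenyl]-3-hydroxypropanal
Conditions: i-Bu2AlH, THF, −78 °C; aq. potassium sodium tartrate
Reagents that add atoms: none
Why: Weinreb amide reduction stops at the aldehyde through the chelated tetrahedral intermediate, as in step 5.

Step 9
Reactants: 3 1,2-bis(benzyloxy)-3-bromo-4-iodobenzene
Product: 13 [3,4-bis(benzyloxy)-2-bromophenyl]magnesium chloride, LiCl complex, as a THF solution
Conditions: iPrMgCl·LiCl, THF, −20 °C; solution kept at −20 °C, titrated and used at once, one portion in step 10 and one in step 12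
Reagents that add atoms: isopropylmagnesium chloride–lithium chloride complex, CC(C)[Mg]Cl.[Li+].[Cl-]
Why: Iodine–magnesium exchange with the Knochel-type reagent should take place only at the carbon–iodine bond, the weaker of the two carbon–halogen bonds, and the ortho-bromo aryl Grignard reagent formed should not eliminate to the aryne while it is kept cold.

Step 10
Reactants: 13 [3,4-bis(benzyloxy)-2-bromophenyl]magnesium chloride, LiCl complex; 8 (2S,3R)-2-(benzyloxy)-3-[3,4-bis(benzyloxy)phenyl]-3-hydroxypropanal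
Product: 15 (2R,3R,4RS)-3,7,8-tris(benzyloxy)-2-[3,4-bis(benzyloxy)phenyl]chroman-4-ol, via bromo diol 14 (not isolated)
Conditions: 8, LiN(SiMe3)2, THF, −78 °C; then 13 (THF solution), −78 to 0 °C; THF removed under reduced pressure; then CuI (20 mol%), 3,4,7,8-tetramethyl-1,10-phenanthroline, Cs2CO3, toluene, 110 °C, same flask
Reagents that add atoms: none
Why: The ortho-bromo aryl Grignard reagent 13, with magnesium on the later C4a, adds to the aldehyde carbon of the lithium alkoxide of 8 and so forms C4–C4a; after the change of solvent the C2 alkoxide of 14 is joined to the brominated carbon C8a by copper-catalysed Ullmann-type O-arylation (oxidative addition of C8a–Br to the copper alkoxide, then reductive elimination), which forms O1–C8a. The closest known reaction types are the addition of ortho-haloaryl Grignard reagents to alpha-alkoxy aldehydes and the copper-catalysed cyclisation of 3-(2-bromoaryl)propan-1-ols to chromans. The one ring that closes, pyran ring C, forms by 6-exo attack of O1 on an aromatic carbon; the C4 alkoxide cannot compete, because it would close a four-membered ring, and O3 is blocked as its benzyl ether. C2 and C3 come unchanged from the aldol adduct, because once the aldehyde has reacted no acidic C–H next to a carbonyl group and no retro-aldol path remain under the basic conditions; the new centre C4 needs no control, since it is ionised in steps 11 and 16. The step needs site selectivity on ring A, and the halogen pattern secures it: magnesium was placed at the iodinated C4a in step 9, and the only carbon–halogen bond left for copper is C8a–Br beside the C8 benzyloxy group.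

Step 11
Reactants: 15 (2R,3R,4RS)-3,7,8-tris(benzyloxy)-2-[3,4-bis(benzyloxy)phenyl]chroman-4-ol
Product: 16 (2R,3S,4S)-4-(benzylsulfanyl)-3,7,8-tris(benzyloxy)-2-[3,4-bis(benzyloxy)phenyl]chromane
Conditions: BnSH, BF3·OEt2 (cat.), CH2Cl2, −40 to 0 °C
Reagents that add atoms: benzyl mercaptan, SCc1ccccc1
Why: SN1 thiolysis of a flavan-4-ol, in which the C4 cation is stabilised by O1 and the 7-benzyloxy group and the thiol should enter from the face opposite the 3-benzyloxy group, makes both C4 epimers converge on the 3,4-trans sulfide.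

Step 12
Reactants: 13 [3,4-bis(benzyloxy)-2-bromophenyl]magnesium chloride, LiCl complex; 12 (2S,3R)-2-(benzyloxy)-3-[4-(benzyloxy)phenyl]-3-hydroxypropanal
Product: 18 (2R,3R,4RS)-3,7,8-tris(benzyloxy)-2-[4-(benzyloxy)phenyl]chroman-4-ol, via bromo diol 17 (not isolated)
Conditions: 12, LiN(SiMe3)2, THF, −78 °C; then 13 (THF solution), −78 to 0 °C; THF removed under reduced pressure; then CuI (20 mol%), 3,4,7,8-tetramethyl-1,10-phenanthroline, Cs2CO3, toluene, 110 °C, same flask
Reagents that add atoms: none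
Why: The same one-pot Grignard addition and Ullmann-type O-arylation as in step 10, run on the second portion of 13, builds the pyran ring of the lower unit, with C2 and C3 untouched and C4 formed as a mixture that step 13 removes.

Step 13
Reactants: 18 (2R,3R,4RS)-3,7,8-tris(benzyloxy)-2-[4-(benzyloxy)phenyl]chroman-4-ol
Product: 19 (2R,3S)-3,7,8-tris(benzyloxy)-2-[4-(benzyloxy)phenyl]chroman-4-one
Conditions: Dess–Martin periodinane, NaHCO3, CH2Cl2, 0 °C
Reagents that add atoms: none
Why: Dess–Martin oxidation of the benzylic alcohol under buffered, non-basic conditions should erase the C4 mixture and leave the epimerisable C3 of the 2,3-cis flavanone intact.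

Step 14
Reactants: 19 (2R,3S)-3,7,8-tris(benzyloxy)-2-[4-(benzyloxy)phenyl]chroman-4-one
Product: 20 (2R,3R,4R)-3,7,8-tris(benzyloxy)-2-[4-(benzyloxy)phenyl]chroman-4-ol
Conditions: NaBH4, MeOH/THF, −40 °C
Reagents that add atoms: none
Why: Borohydride reduction of the cyclic aryl ketone should deliver hydride axially from the face opposite the axial 3-benzyloxy group and the 2-aryl group, which places the new 4-hydroxyl cis to both (all-cis, 4R).

Step 15
Reactants: 20 (2R,3R,4R)-3,7,8-tris(benzyloxy)-2-[4-(benzyloxy)phenyl]chroman-4-ol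
Product: 21 (−)-teracacidin
Conditions: H2 (1 atm), Pd(OH)2/C, EtOAc/MeOH, rt
Reagents that add atoms: none
Why: Hydrogenolysis of the four benzyl ethers under neutral conditions, which should be faster than cleavage of the benzylic C4–OH bond, frees the phenols that make C6 nucleophilic.

Step 16
Reactants: 16 (2R,3S,4S)-4-(benzylsulfanyl)-3,7,8-tris(benzyloxy)-2-[3,4-bis(benzyloxy)phenyl]chromane; 21 (−)-teracacidin
Product: 22 penta-O-benzyl ether of the target (upper unit benzylated)
Conditions: AgBF4, 2,6-di-tert-butylpyridine, THF, 0 °C, dark, 21 in excess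
Reagents that add atoms: none
Why: Thiophilic activation followed by Friedel–Crafts alkylation, in which the C4 cation of the upper unit is attacked by C6 of 21 (ortho to the 7-hydroxyl, para to O1) from the face opposite the 3-benzyloxy group, should set the interflavanyl bond 3,4-trans (4S) while the C4 hydroxyl of 21 stays un-ionised under these buffered conditions.

Step 17
Reactants: 22 penta-O-benzyl ether of the target
Product: 23 target, (2R,3R,4R)-6-[(2R,3R,4S)-2-(3,4-dihydroxyphenyl)-3,7,8-trihydroxychroman-4-yl]-2-(4-hydroxyphenyl)chroman-3,4,7,8-tetrol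
Conditions: H2 (1 atm), Pd(OH)2/C, EtOAc/MeOH, rt
Reagents that add atoms: none
Why: Hydrogenolysis removes the five remaining benzyl ethers without touching a stereocentre.

Compound list
1 | 3-bromobenzene-1,2-diol (3-bromocatechol) | Oc1cccc(Br)c1O | starting material
2 | 1,2-bis(benzyloxy)-3-bromobenzene | Brc1cccc(OCc2ccccc2)c1OCc1ccccc1 | intermediate
3 | 1,2-bis(benzyloxy)-3-bromo-4-iodobenzene | Ic1ccc(OCc2ccccc2)c(OCc2ccccc2)c1Br | intermediate
4 | (S)-4-benzyl-3-[(benzyloxy)acetyl]oxazolidin-2-one | O=C1OC[C@H](Cc2ccccc2)N1C(=O)COCc1ccccc1 | starting material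
5 | 3,4-bis(benzyloxy)benzaldehyde | O=Cc1ccc(OCc2ccccc2)c(OCc2ccccc2)c1 | starting material
6 | (S)-4-benzyl-3-[(2S,3R)-2-(benzyloxy)-3-[3,4-bis(benzyloxy)phenyl]-3-hydroxypropanoyl]oxazolidin-2-one | O[C@H](c1ccc(OCc2ccccc2)c(OCc2ccccc2)c1)[C@@H](C(=O)N1[C@@H](Cc2ccccc2)COC1=O)OCc1ccccc1 | intermediate
7 | (2S,3R)-2-(benzyloxy)-3-[3,4-bis(benzyloxy)phenyl]-3-hydroxy-N-methoxy-N-methylpropanamide | O[C@H](c1ccc(OCc2ccccc2)c(OCc2ccccc2)c1)[C@@H](C(=O)N(C)OC)OCc1ccccc1 | intermediate
8 | (2S,3R)-2-(benzyloxy)-3-[3,4-bis(benzyloxy)phenyl]-3-hydroxypropanal | O[C@H](c1ccc(OCc2ccccc2)c(OCc2ccccc2)c1)[C@@H](C=O)OCc1ccccc1 | intermediate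
9 | 4-(benzyloxy)benzaldehyde | O=Cc1ccc(OCc2ccccc2)cc1 | starting material
10 | (S)-4-benzyl-3-[(2S,3R)-2-(benzyloxy)-3-[4-(benzyloxy)phenyl]-3-hydroxypropanoyl]oxazolidin-2-one | O[C@H](c1ccc(OCc2ccccc2)cc1)[C@@H](C(=O)N1[C@@H](Cc2ccccc2)COC1=O)OCc1ccccc1 | intermediate
11 | (2S,3R)-2-(benzyloxy)-3-[4-(benzyloxy)phenyl]-3-hydroxy-N-methoxy-N-methylpropanamide | O[C@H](c1ccc(OCc2ccccc2)cc1)[C@@H](C(=O)N(C)OC)OCc1ccccc1 | intermediate
12 | (2S,3R)-2-(benzyloxy)-3-[4-(benzyloxy)phenyl]-3-hydroxypropanal | O[C@H](c1ccc(OCc2ccccc2)cc1)[C@@H](C=O)OCc1ccccc1 | intermediate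
13 | [3,4-bis(benzyloxy)-2-bromophenyl]magnesium chloride, LiCl complex, used as a THF solution | Cl[Mg]c1ccc(OCc2ccccc2)c(OCc2ccccc2)c1Br | intermediate
14 | (1RS,2S,3R)-2-(benzyloxy)-1-[3,4-bis(benzyloxy)-2-bromophenyl]-3-[3,4-bis(benzyloxy)phenyl]propane-1,3-diol, formed as its metal alkoxide, not isolated | O[C@H](c1ccc(OCc2ccccc2)c(OCc2ccccc2)c1)[C@@H](C(O)c1ccc(OCc2ccccc2)c(OCc2ccccc2)c1Br)OCc1ccccc1 | intermediate
15 | (2R,3R,4RS)-3,7,8-tris(benzyloxy)-2-[3,4-bis(benzyloxy)phenyl]chroman-4-ol (2,3-cis, C4 epimers) | OC1c2ccc(OCc3ccccc3)c(OCc3ccccc3)c2O[C@H](c2ccc(OCc3ccccc3)c(OCc3ccccc3)c2)[C@@H]1OCc1ccccc1 | intermediate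
16 | (2R,3S,4S)-4-(benzylsulfanyl)-3,7,8-tris(benzyloxy)-2-[3,4-bis(benzyloxy)phenyl]chromane (2,3-cis-3,4-trans) | C(c1ccccc1)S[C@H]1c2ccc(OCc3ccccc3)c(OCc3ccccc3)c2O[C@H](c2ccc(OCc3ccccc3)c(OCc3ccccc3)c2)[C@@H]1OCc1ccccc1 | intermediate
17 | (1RS,2S,3R)-2-(benzyloxy)-1-[3,4-bis(benzyloxy)-2-bromophenyl]-3-[4-(benzyloxy)phenyl]propane-1,3-diol, formed as its metal alkoxide, not isolated | O[C@H](c1ccc(OCc2ccccc2)cc1)[C@@H](C(O)c1ccc(OCc2ccccc2)c(OCc2ccccc2)c1Br)OCc1ccccc1 | intermediate
18 | (2R,3R,4RS)-3,7,8-tris(benzyloxy)-2-[4-(benzyloxy)phenyl]chroman-4-ol (2,3-cis, C4 epimers) | OC1c2ccc(OCc3ccccc3)c(OCc3ccccc3)c2O[C@H](c2ccc(OCc3ccccc3)cc2)[C@@H]1OCc1ccccc1 | intermediate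
19 | (2R,3S)-3,7,8-tris(benzyloxy)-2-[4-(benzyloxy)phenyl]chroman-4-one (2,3-cis) | O=C1c2ccc(OCc3ccccc3)c(OCc3ccccc3)c2O[C@H](c2ccc(OCc3ccccc3)cc2)[C@@H]1OCc1ccccc1 | intermediate
20 | (2R,3R,4R)-3,7,8-tris(benzyloxy)-2-[4-(benzyloxy)phenyl]chroman-4-ol (all-cis) | O[C@@H]1c2ccc(OCc3ccccc3)c(OCc3ccccc3)c2O[C@H](c2ccc(OCc3ccccc3)cc2)[C@@H]1OCc1ccccc1 | intermediate
21 | (−)-teracacidin, (2R,3R,4R)-2-(4-hydroxyphenyl)chroman-3,4,7,8-tetrol | Oc1ccc([C@H]2Oc3c(ccc(O)c3O)[C@@H](O)[C@H]2O)cc1 | intermediate
22 | (2R,3R,4R)-6-[(2R,3R,4S)-3,7,8-tris(benzyloxy)-2-[3,4-bis(benzyloxy)phenyl]chroman-4-yl]-2-(4-hydroxyphenyl)chroman-3,4,7,8-tetrol | Oc1ccc([C@H]2Oc3c(cc([C@H]4c5ccc(OCc6ccccc6)c(OCc6ccccc6)c5O[C@H](c5ccc(OCc6ccccc6)c(OCc6ccccc6)c5)[C@@H]4OCc4ccccc4)c(O)c3O)[C@@H](O)[C@H]2O)cc1 | intermediate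
23 | (2R,3R,4R)-6-[(2R,3R,4S)-2-(3,4-dihydroxyphenyl)-3,7,8-trihydroxychroman-4-yl]-2-(4-hydroxyphenyl)chroman-3,4,7,8-tetrol | Oc1ccc([C@H]2Oc3c(cc([C@H]4c5ccc(O)c(O)c5O[C@H](c5ccc(O)c(O)c5)[C@@H]4O)c(O)c3O)[C@@H](O)[C@H]2O)cc1 | target

Total step count: 17. Longest linear sequence: 9 steps (from 1 through steps 1, 2, 9 and 12 to 17; the same length from 4 and 9 through steps 6 to 8 and 12 to 17).

Steps most likely to fail

Step 10 (key step). The lithium alkoxide of 8 may undergo retro-aldol cleavage or epimerise at the alpha carbon before 13 has added, and 13 may lose MgBrCl to an aryne as the mixture warms. The copper cycle may also stall at the C8a–Br bond, which is flanked on both sides and sits next to a chelating benzylic alkoxide, so that reduction of the C–Br bond outruns ring closure. The fallback uses fluoride as the leaving group, closes the ring without a metal catalyst and separates the two stages; it sets out from 8. 3-Fluorocatechol is benzylated (BnBr, K2CO3, DMF) to 1,2-bis(benzyloxy)-3-fluorobenzene F1 and brominated with N-bromosuccinimide, para to the conjugating benzyloxy group, to 1,2-bis(benzyloxy)-4-bromo-3-fluorobenzene F2. Bromine–lithium exchange (n-BuLi, THF, −78 °C, where the ortho-fluoro aryllithium does not eliminate) and addition to the lithium alkoxide of 8 should give, after work-up, the fluoro diol F3. KN(SiMe3)2 and 18-crown-6 in DMF at 80 °C then close the ring by intramolecular nucleophilic aromatic substitution of fluoride by the C2 alkoxide, which returns to the route at 15.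

Step 16. The C4 cation may be captured at C5 or at a hydroxyl oxygen of 21 instead of at C6, and acid set free during the reaction may drive self-condensation of 21 through its own C4 hydroxyl. The fallback uses a fully protected nucleophile; it sets out from 20 and 16. Acetylation (Ac2O, pyridine, DMAP) gives the 4-O-acetyl derivative of 20 F4, which has no free hydroxyl and no ionisable C4 oxygen. Coupling with 16 (AgBF4, CH2Cl2, 0 °C) should give the nona-O-benzyl dimer acetate F5, with C6 (para to O1, ortho to the 7-benzyloxy group) as the only activated, unhindered ring position. K2CO3 in MeOH/THF removes the acetate to give the nona-O-benzyl dimer F6, and hydrogenolysis over Pd(OH)2/C returns to the route at 23.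

Step 17. The benzylic C4–O bond of the lower unit, or the doubly benzylic interflavanyl bond, may be cleaved during the longer exposure needed to remove five benzyl ethers from the dimer. The fallback removes the benzyl groups of the upper unit at the ketone level and unites the free phenols last, so that no hydrogenolysis is run on the dimer; it sets out from 15. Dess–Martin oxidation gives (2R,3S)-3,7,8-tris(benzyloxy)-2-[3,4-bis(benzyloxy)phenyl]chroman-4-one F7. Hydrogenolysis over Pd(OH)2/C, now with no benzylic hydroxyl in the molecule, gives the free 2,3-cis dihydroflavonol F8. NaBH4 in EtOH at 0 °C reduces it to (−)-melacacidin F9, and thiolysis with BnSH in AcOH gives (2R,3S,4S)-4-(benzylsulfanyl)-2-(3,4-dihydroxyphenyl)chroman-3,7,8-triol F10. AgBF4 in THF with an excess of 21 then forms the interflavanyl bond and returns to the route at 23 with no protecting group left to remove.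

Further compounds
F1 | step 10 | 1,2-bis(benzyloxy)-3-fluorobenzene | Fc1cccc(OCc2ccccc2)c1OCc1ccccc1
F2 | step 10 | 1,2-bis(benzyloxy)-4-bromo-3-fluorobenzene | Brc1ccc(OCc2ccccc2)c(OCc2ccccc2)c1F
F3 | step 10 | (1RS,2S,3R)-2-(benzyloxy)-1-[3,4-bis(benzyloxy)-2-fluorophenyl]-3-[3,4-bis(benzyloxy)phenyl]propane-1,3-diol | O[C@H](c1ccc(OCc2ccccc2)c(OCc2ccccc2)c1)[C@@H](C(O)c1ccc(OCc2ccccc2)c(OCc2ccccc2)c1F)OCc1ccccc1
F4 | step 16 | 4-O-acetyl derivative of 20 (all-cis) | CC(=O)O[C@@H]1c2ccc(OCc3ccccc3)c(OCc3ccccc3)c2O[C@H](c2ccc(OCc3ccccc3)cc2)[C@@H]1OCc1ccccc1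
F5 | step 16 | nona-O-benzyl ether of the target carrying an acetate on the C4 oxygen of the lower unit | c1ccccc1COc1ccc([C@H]2Oc3c(cc([C@H]4c5ccc(OCc6ccccc6)c(OCc6ccccc6)c5O[C@H](c5ccc(OCc6ccccc6)c(OCc6ccccc6)c5)[C@@H]4OCc4ccccc4)c(OCc4ccccc4)c3OCc3ccccc3)[C@@H](OC(C)=O)[C@H]2OCc2ccccc2)cc1
F6 | step 16 | nona-O-benzyl ether of the target with the C4 hydroxyl of the lower unit free | c1ccccc1COc1ccc([C@H]2Oc3c(cc([C@H]4c5ccc(OCc6ccccc6)c(OCc6ccccc6)c5O[C@H](c5ccc(OCc6ccccc6)c(OCc6ccccc6)c5)[C@@H]4OCc4ccccc4)c(OCc4ccccc4)c3OCc3ccccc3)[C@@H](O)[C@H]2OCc2ccccc2)cc1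
F7 | step 17 | (2R,3S)-3,7,8-tris(benzyloxy)-2-[3,4-bis(benzyloxy)phenyl]chroman-4-one | O=C1c2ccc(OCc3ccccc3)c(OCc3ccccc3)c2O[C@H](c2ccc(OCc3ccccc3)c(OCc3ccccc3)c2)[C@@H]1OCc1ccccc1
F8 | step 17 | (2R,3S)-2-(3,4-dihydroxyphenyl)-3,7,8-trihydroxychroman-4-one | O=C1c2ccc(O)c(O)c2O[C@H](c2ccc(O)c(O)c2)[C@@H]1O
F9 | step 17 | (−)-melacacidin, (2R,3R,4R)-2-(3,4-dihydroxyphenyl)chroman-3,4,7,8-tetrol | O[C@@H]1c2ccc(O)c(O)c2O[C@H](c2ccc(O)c(O)c2)[C@@H]1O
F10 | step 17 | (2R,3S,4S)-4-(benzylsulfanyl)-2-(3,4-dihydroxyphenyl)chroman-3,7,8-triol | C(c1ccccc1)S[C@H]1c2ccc(O)c(O)c2O[C@H](c2ccc(O)c(O)c2)[C@@H]1O
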